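**Plan**

1. Labels: ring A is the benzoic acid ring (C4a, C5–C8, C8a; OH on C5 and C6, CO2H on C7) and ring B the saturated ring (C1 bears the side chain, C2 and C3 are CH2, C4 bears CH3). The side chain is C1' (CH carrying the C1'' hydroxymethyl), C2'–C4' (CH2), C5' (CH carrying CH3) and C6' (CH2OH).
2. Retrosynthetic cuts, in order: the two aryl methyl ethers and the two silyl ethers; C7–CO2H (ortho-lithiation, CO2); C8a–C1 of ring B (Heck closure); C1=C1' (Wittig); C1'–C2' (ylide alkylation) and C4–C4a (conjugate arylation).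
3. Enabling feature: C1 and C1' are neighbouring CH centres and C1' carries the C1'' hydroxymethyl. The pair is therefore what remains when the aryl carbon C8a and a hydrogen add to the same face of an (E)-C1=C1'(CH2OH) allylic alcohol hanging from C4a through C4–C3–C2; ring B forms in the same event.
4. Forward: an aryl piece (C4 set, Br on C8a, aldehyde at C1) and a C1'–C6' ylide are joined by Wittig olefination and the ester is reduced to the allylic alcohol. Ring B is then closed, and the C1'' aldehyde is reduced, silylated, carboxylated at C7 and unmasked.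
5. Stereochemistry: C4 comes from [Rh(nbd)2]BF4/(S)-BINAP-catalysed arylation of ethyl crotonate and C5' from (R)-3-bromo-2-methylpropan-1-ol. C1 and C1' arise together in the ring closure: their relation from the alkene geometry, the face from the ligand aided by C4.

Key step: step 11

Remark on the chemistry: which BINAP enantiomer is matched with the C4 centre in step 11 cannot be read from the structure and is not assigned in advance.

**Route**

Step 1
Reactants: 1 2,3-dimethoxyphenylboronic acid; 2 ethyl (E)-crotonate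
Product: 3 ethyl (3R)-3-(2,3-dimethoxyphenyl)butanoate
Conditions: [Rh(nbd)2]BF4 (2 mol %; nbd = norbornadiene), (S)-BINAP (2.2 mol %), Et3N, 1,4-dioxane–H2O, 30 °C
Reagents that add atoms: none
Why: Rhodium-catalysed asymmetric 1,4-addition of an arylboronic acid to an enoate (Hayashi–Miyaura reaction); the aryl–rhodium/(S)-BINAP species should add to the enantioface of the (E)-crotonate that gives C4 as R, the sense expected from the established facial model for (E)-enoates, and the antipodal ligand would be taken should the sense prove opposite.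

Step 2
Reactants: 3 ethyl (3R)-3-(2,3-dimethoxyphenyl)butanoate
Product: 4 ethyl (3R)-3-(6-bromo-2,3-dimethoxyphenyl)butanoate
Conditions: NBS, MeCN, 0 °C → rt
Reagents that add atoms: N-bromosuccinimide, O=C1CCC(=O)N1Br
Why: Electrophilic aromatic bromination; the C6 methoxy lies in the ring plane and directs para to C8a, whereas the C5 methoxy is twisted out of conjugation by its two ortho neighbours, so bromine should enter next to the side chain.

Step 3
Reactants: 4 ethyl (3R)-3-(6-bromo-2,3-dimethoxyphenyl)butanoate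
Product: 6 (3R)-3-(6-bromo-2,3-dimethoxyphenyl)butanal, via aluminium hemiacetal 5 (not isolated)
Conditions: i-Bu2AlH (1.1 equiv.), CH2Cl2, −78 °C; MeOH, then aqueous work-up
Reagents that add atoms: none
Why: Partial ester reduction with i-Bu2AlH; the tetrahedral aluminium hemiacetal persists at −78 °C and releases the aldehyde only on work-up, and C4 is not next to the carbonyl and cannot epimerise.

Step 4
Reactants: 6 (3R)-3-(6-bromo-2,3-dimethoxyphenyl)butanal
Product: 8 (4R)-4-(6-bromo-2,3-dimethoxyphenyl)pentanal, via enol ether 7 (not isolated)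
Conditions: Ph3P(CH2OMe)Cl, KN(SiMe3)2, THF, 0 °C → rt; then 2 M aq. HCl, THF, rt
Reagents that add atoms: (methoxymethyl)triphenylphosphonium chloride, COC[P+](c1ccccc1)(c1ccccc1)c1ccccc1.[Cl-]; water, O
Why: Wittig methoxymethylenation followed by acid hydrolysis of the enol ether is the standard one-carbon homologation of an aldehyde and installs C1; the aryl bromide and methyl ethers are inert to both operations.

Step 5
Reactants: 9 (2R)-3-bromo-2-methylpropan-1-ol
Product: 10 [(2R)-3-bromo-2-methylpropoxy](tert-butyl)dimethylsilane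
Conditions: TBSCl, imidazole, CH2Cl2, 0 °C → rt
Reagents that add atoms: tert-butyldimethylsilyl chloride, CC(C)(C)[Si](C)(C)Cl
Why: Standard silylation of a primary alcohol; the C5' centre is carried in from the commercial bromo alcohol and is not touched.

Step 6
Reactants: 10 [(2R)-3-bromo-2-methylpropoxy](tert-butyl)dimethylsilane
Product: 12 (4S)-5-((tert-butyldimethylsilyl)oxy)-4-methylpentan-1-ol, via Grignard reagent 11 (not isolated)
Conditions: Mg, THF, 40 °C; then ethylene oxide, CuBr·SMe2 (5 mol %), THF, −30 → 0 °C; aq. NH4Cl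
Reagents that add atoms: ethylene oxide, C1CO1
Why: Grignard formation and copper-catalysed ring opening of ethylene oxide is the standard two-carbon homologation of an alkyl halide to a primary alcohol and adds C3' and C2'; the stereocentre is β to magnesium and is not involved, its descriptor changing from R to S only because the bromomethyl group has become a lower-ranked alkyl chain.

Step 7
Reactants: 12 (4S)-5-((tert-butyldimethylsilyl)oxy)-4-methylpentan-1-ol
Product: 13 tert-butyl{[(2S)-5-iodo-2-methylpentyl]oxy}dimethylsilane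
Conditions: I2, PPh3, imidazole, CH2Cl2, 0 °C → rt
Reagents that add atoms: iodine, II
Why: Appel-type iodination of a primary alcohol through the alkoxyphosphonium iodide; the imidazole buffer keeps the silyl ether intact.

Step 8
Reactants: 13 tert-butyl{[(2S)-5-iodo-2-methylpentyl]oxy}dimethylsilane; 14 ethyl (triphenylphosphoranylidene)acetate
Product: 16 ethyl (6S)-7-((tert-butyldimethylsilyl)oxy)-6-methyl-2-(triphenylphosphoranylidene)heptanoate, via phosphonium iodide 15 (not isolated)
Conditions: 14 (2.2 equiv.), MeCN, reflux; concentration, trituration with toluene–Et2O and filtration of the phosphonium salt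
Reagents that add atoms: none
Why: C-alkylation of a stabilised phosphorus ylide by a primary iodide forms the C1'–C2' bond, and the second equivalent of ylide deprotonates the new phosphonium salt (transylidation) to give the α-alkylated ylide.

Step 9
Reactants: 8 (4R)-4-(6-bromo-2,3-dimethoxyphenyl)pentanal; 16 ethyl (6S)-7-((tert-butyldimethylsilyl)oxy)-6-methyl-2-(triphenylphosphoranylidene)heptanoate
Product: 17 ethyl (2E,6R)-6-(6-bromo-2,3-dimethoxyphenyl)-2-[(4S)-5-((tert-butyldimethylsilyl)oxy)-4-methylpentyl]hept-2-enoate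
Conditions: toluene, 90 °C
Reagents that add atoms: none
Why: Wittig olefination with an α-alkylated stabilised ylide gives the (E)-trisubstituted enoate, in which the C2 tether and the C2' chain are cis, as required for step 11.

Step 10
Reactants: 17 ethyl (2E,6R)-6-(6-bromo-2,3-dimethoxyphenyl)-2-[(4S)-5-((tert-butyldimethylsilyl)oxy)-4-methylpentyl]hept-2-enoate
Product: 18 (2E,6R)-6-(6-bromo-2,3-dimethoxyphenyl)-2-[(4S)-5-((tert-butyldimethylsilyl)oxy)-4-methylpentyl]hept-2-en-1-ol
Conditions: i-Bu2AlH (2.5 equiv.), CH2Cl2, −78 → 0 °C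
Reagents that add atoms: none
Why: 1,2-Reduction of an enoate with i-Bu2AlH gives the allylic alcohol with the alkene geometry unchanged; the aryl bromide and silyl ether are stable at low temperature.

Step 11
Reactants: 18 (2E,6R)-6-(6-bromo-2,3-dimethoxyphenyl)-2-[(4S)-5-((tert-butyldimethylsilyl)oxy)-4-methylpentyl]hept-2-en-1-ol
Product: 19 (2S,6S)-7-((tert-butyldimethylsilyl)oxy)-2-[(1S,4R)-5,6-dimethoxy-4-methyl-1,2,3,4-tetrahydronaphthalen-1-yl]-6-methylheptanal
Conditions: Pd(OAc)2 (10 mol %), BINAP (15 mol %; ligand enantiomer chosen for the (1S,1'S) product), Ag3PO4 (1.2 equiv.), degassed DMF, 80 °C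
Reagents that add atoms: none
Why: Proposed new method: oxidative addition of the C8a–Br bond to zerovalent palladium and removal of bromide by Ag3PO4 should give a cationic, BINAP-bound aryl–palladium that adds syn across C1=C1' (aryl to C1, palladium to C1'), after which β-hydride elimination toward the C1'' carbinol and reinsertion with reversed regiochemistry return that hydrogen to C1' on the face palladium held, and the α-hydroxyalkyl palladium collapses to the aldehyde with release of zerovalent palladium. The closest known reactions are the Heck arylation of allylic alcohols to β-aryl carbonyl compounds, the enantioselective redox-relay Heck arylation of alkenols and the asymmetric intramolecular Heck cyclisation under cationic conditions; their merger in one ring closure that also fixes the carbon next to the aryl-bearing centre has not been shown. Ring B closes 6-exo-trig, because the C2–C3–C4 tether makes attack at C1 far easier than 7-endo attack at C1'. C1 is set by the alkene face the catalyst selects, with the chiral bisphosphine as the main control element and the C4 methyl, held pseudoaxial by the neighbouring C5 methoxy, as a supporting one expected to favour the trans ring; C1' is set relative to C1 by the E geometry, since aryl and hydrogen reach the same face, which gives the (1S,1'S) pair. The step needs palladium to travel to C1'' and not into the C2' chain or back to the benzylic C1–H, which the hydroxyl group should secure as the thermodynamic end point of chain walking. It also needs the palladium hydride to stay bound to the enol, which a halide-free cationic metal carrying a chelating bisphosphine should favour, and Ag3PO4 is chosen as a weak, non-oxidising base so that neither the allylic alcohol nor the α-centre of the aldehyde is attacked.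

Step 12
Reactants: 19 (2S,6S)-7-((tert-butyldimethylsilyl)oxy)-2-[(1S,4R)-5,6-dimethoxy-4-methyl-1,2,3,4-tetrahydronaphthalen-1-yl]-6-methylheptanal
Product: 20 (2S,6S)-7-((tert-butyldimethylsilyl)oxy)-2-[(1S,4R)-5,6-dimethoxy-4-methyl-1,2,3,4-tetrahydronaphthalen-1-yl]-6-methylheptan-1-ol
Conditions: NaBH4, MeOH–THF, 0 °C (on the filtered, unchromatographed aldehyde)
Reagents that add atoms: none
Why: Hydride reduction of the aldehyde at 0 °C, carried out at once on the crude material, removes the acidic α-hydrogen at C1' before it can epimerise.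

Step 13
Reactants: 20 (2S,6S)-7-((tert-butyldimethylsilyl)oxy)-2-[(1S,4R)-5,6-dimethoxy-4-methyl-1,2,3,4-tetrahydronaphthalen-1-yl]-6-methylheptan-1-ol
Product: 21 (1S,4R)-1-[(2S,6S)-1,7-bis((tert-butyldimethylsilyl)oxy)-6-methylheptan-2-yl]-5,6-dimethoxy-4-methyl-1,2,3,4-tetrahydronaphthalene
Conditions: TBSCl, imidazole, DMF, rt
Reagents that add atoms: tert-butyldimethylsilyl chloride, CC(C)(C)[Si](C)(C)Cl
Why: Silylation of the C1'' alcohol leaves no acidic hydrogen for the organolithium step that follows.

Step 14
Reactants: 21 (1S,4R)-1-[(2S,6S)-1,7-bis((tert-butyldimethylsilyl)oxy)-6-methylheptan-2-yl]-5,6-dimethoxy-4-methyl-1,2,3,4-tetrahydronaphthalene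
Product: 23 (5R,8S)-8-[(2S,6S)-1,7-bis((tert-butyldimethylsilyl)oxy)-6-methylheptan-2-yl]-3,4-dimethoxy-5-methyl-5,6,7,8-tetrahydronaphthalene-2-carboxylic acid, via aryllithium 22 (not isolated)
Conditions: n-BuLi, TMEDA, Et2O, 0 °C → rt; CO2, −78 °C → rt; cold 1 M HCl
Reagents that add atoms: carbon dioxide, O=C=O
Why: Directed ortho-metalation; C7 is the only ring position ortho to a methoxy group (C6-OMe), so lithiation and carboxylation should occur there, as with simple veratroles.

Step 15
Reactants: 23 (5R,8S)-8-[(2S,6S)-1,7-bis((tert-butyldimethylsilyl)oxy)-6-methylheptan-2-yl]-3,4-dimethoxy-5-methyl-5,6,7,8-tetrahydronaphthalene-2-carboxylic acid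
Product: 24 (5R,8S)-8-[(2S,6S)-1,7-dihydroxy-6-methylheptan-2-yl]-3,4-dimethoxy-5-methyl-5,6,7,8-tetrahydronaphthalene-2-carboxylic acid
Conditions: 2 M aq. HCl, THF, rt
Reagents that add atoms: none
Why: Acid hydrolysis of two primary silyl ethers; methanol is avoided so that the acid is not esterified, and the silyl groups are removed before BBr3 because that reagent can turn silyl ethers into alkyl bromides.

Step 16
Reactants: 24 (5R,8S)-8-[(2S,6S)-1,7-dihydroxy-6-methylheptan-2-yl]-3,4-dimethoxy-5-methyl-5,6,7,8-tetrahydronaphthalene-2-carboxylic acid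
Product: 25 (5R,8S)-8-[(2S,6S)-1,7-dihydroxy-6-methylheptan-2-yl]-3,4-dihydroxy-5-methyl-5,6,7,8-tetrahydronaphthalene-2-carboxylic acid (CNP0255074.1)
Conditions: BBr3 (6 equiv.), CH2Cl2, −78 → 0 °C; H2O
Reagents that add atoms: none
Why: Lewis-acid cleavage of aryl methyl ethers with BBr3, the usual route from 2,3-dimethoxybenzoic acids to 2,3-dihydroxybenzoic acids; the alcohols and the acid are held as boron esters at low temperature and are released on hydrolysis.

**Compound list**

1 | 2,3-dimethoxyphenylboronic acid | COc1cccc(B(O)O)c1OC | starting material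
2 | ethyl (E)-crotonate | CCOC(=O)/C=C/C | starting material
3 | ethyl (3R)-3-(2,3-dimethoxyphenyl)butanoate | CCOC(=O)C[C@@H](C)c1cccc(OC)c1OC | intermediate
4 | ethyl (3R)-3-(6-bromo-2,3-dimethoxyphenyl)butanoate | CCOC(=O)C[C@@H](C)c1c(Br)ccc(OC)c1OC | intermediate
5 | [(3R)-3-(6-bromo-2,3-dimethoxyphenyl)-1-ethoxybutoxy]bis(2-methylpropyl)aluminium (aluminium hemiacetal, both epimers at the acetal carbon) | CCOC(C[C@@H](C)c1c(Br)ccc(OC)c1OC)O[Al](CC(C)C)CC(C)C | intermediate
6 | (3R)-3-(6-bromo-2,3-dimethoxyphenyl)butanal | O=CC[C@@H](C)c1c(Br)ccc(OC)c1OC | intermediate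
7 | 1-bromo-3,4-dimethoxy-2-[(2R)-5-methoxypent-4-en-2-yl]benzene (enol ether, E/Z mixture) | COC=CC[C@@H](C)c1c(Br)ccc(OC)c1OC | intermediate
8 | (4R)-4-(6-bromo-2,3-dimethoxyphenyl)pentanal | O=CCC[C@@H](C)c1c(Br)ccc(OC)c1OC | intermediate
9 | (2R)-3-bromo-2-methylpropan-1-ol | C[C@H](CO)CBr | starting material
10 | [(2R)-3-bromo-2-methylpropoxy](tert-butyl)dimethylsilane | C[C@H](CO[Si](C)(C)C(C)(C)C)CBr | intermediate
11 | [(2R)-3-((tert-butyldimethylsilyl)oxy)-2-methylpropyl]magnesium bromide | C[C@H](CO[Si](C)(C)C(C)(C)C)C[Mg]Br | intermediate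
12 | (4S)-5-((tert-butyldimethylsilyl)oxy)-4-methylpentan-1-ol | C[C@H](CO[Si](C)(C)C(C)(C)C)CCCO | intermediate
13 | tert-butyl{[(2S)-5-iodo-2-methylpentyl]oxy}dimethylsilane | C[C@H](CO[Si](C)(C)C(C)(C)C)CCCI | intermediate
14 | ethyl (triphenylphosphoranylidene)acetate | CCOC(=O)C=P(c1ccccc1)(c1ccccc1)c1ccccc1 | starting material
15 | [(6S)-7-((tert-butyldimethylsilyl)oxy)-1-ethoxy-6-methyl-1-oxoheptan-2-yl]triphenylphosphonium iodide (both epimers at C2) | CCOC(=O)C(CCC[C@H](C)CO[Si](C)(C)C(C)(C)C)[P+](c1ccccc1)(c1ccccc1)c1ccccc1.[I-] | intermediate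
16 | ethyl (6S)-7-((tert-butyldimethylsilyl)oxy)-6-methyl-2-(triphenylphosphoranylidene)heptanoate | CCOC(=O)C(CCC[C@H](C)CO[Si](C)(C)C(C)(C)C)=P(c1ccccc1)(c1ccccc1)c1ccccc1 | intermediate
17 | ethyl (2E,6R)-6-(6-bromo-2,3-dimethoxyphenyl)-2-[(4S)-5-((tert-butyldimethylsilyl)oxy)-4-methylpentyl]hept-2-enoate | CCOC(=O)/C(CCC[C@H](C)CO[Si](C)(C)C(C)(C)C)=C/CC[C@@H](C)c1c(Br)ccc(OC)c1OC | intermediate
18 | (2E,6R)-6-(6-bromo-2,3-dimethoxyphenyl)-2-[(4S)-5-((tert-butyldimethylsilyl)oxy)-4-methylpentyl]hept-2-en-1-ol | Brc1ccc(OC)c(OC)c1[C@H](C)CC/C=C(/CO)CCC[C@H](C)CO[Si](C)(C)C(C)(C)C | intermediate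
19 | (2S,6S)-7-((tert-butyldimethylsilyl)oxy)-2-[(1S,4R)-5,6-dimethoxy-4-methyl-1,2,3,4-tetrahydronaphthalen-1-yl]-6-methylheptanal | O=C[C@@H](CCC[C@H](C)CO[Si](C)(C)C(C)(C)C)[C@@H]1CC[C@@H](C)c2c1ccc(OC)c2OC | intermediate
20 | (2S,6S)-7-((tert-butyldimethylsilyl)oxy)-2-[(1S,4R)-5,6-dimethoxy-4-methyl-1,2,3,4-tetrahydronaphthalen-1-yl]-6-methylheptan-1-ol | OC[C@@H](CCC[C@H](C)CO[Si](C)(C)C(C)(C)C)[C@@H]1CC[C@@H](C)c2c1ccc(OC)c2OC | intermediate
21 | (1S,4R)-1-[(2S,6S)-1,7-bis((tert-butyldimethylsilyl)oxy)-6-methylheptan-2-yl]-5,6-dimethoxy-4-methyl-1,2,3,4-tetrahydronaphthalene | CC(C)(C)[Si](C)(C)OC[C@@H](CCC[C@H](C)CO[Si](C)(C)C(C)(C)C)[C@@H]1CC[C@@H](C)c2c1ccc(OC)c2OC | intermediate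
22 | [(5R,8S)-8-[(2S,6S)-1,7-bis((tert-butyldimethylsilyl)oxy)-6-methylheptan-2-yl]-3,4-dimethoxy-5-methyl-5,6,7,8-tetrahydronaphthalen-2-yl]lithium | CC(C)(C)[Si](C)(C)OC[C@@H](CCC[C@H](C)CO[Si](C)(C)C(C)(C)C)[C@@H]1CC[C@@H](C)c2c1cc([Li])c(OC)c2OC | intermediate
23 | (5R,8S)-8-[(2S,6S)-1,7-bis((tert-butyldimethylsilyl)oxy)-6-methylheptan-2-yl]-3,4-dimethoxy-5-methyl-5,6,7,8-tetrahydronaphthalene-2-carboxylic acid | CC(C)(C)[Si](C)(C)OC[C@@H](CCC[C@H](C)CO[Si](C)(C)C(C)(C)C)[C@@H]1CC[C@@H](C)c2c1cc(C(=O)O)c(OC)c2OC | intermediate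
24 | (5R,8S)-8-[(2S,6S)-1,7-dihydroxy-6-methylheptan-2-yl]-3,4-dimethoxy-5-methyl-5,6,7,8-tetrahydronaphthalene-2-carboxylic acid | C[C@H](CO)CCC[C@H](CO)[C@@H]1CC[C@@H](C)c2c1cc(C(=O)O)c(OC)c2OC | intermediate
25 | (5R,8S)-8-[(2S,6S)-1,7-dihydroxy-6-methylheptan-2-yl]-3,4-dihydroxy-5-methyl-5,6,7,8-tetrahydronaphthalene-2-carboxylic acid (CNP0255074.1) | C[C@H](CO)CCC[C@H](CO)[C@@H]1CC[C@@H](C)c2c1cc(C(=O)O)c(O)c2O | target

**Step count and risks**

Total step count: 16. Longest linear sequence: 12 steps (steps 5–16 from 9; the arm from 1, steps 1–4 and 9–16, is equally long).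

Steps most likely to fail:

1. Step 11 (proposed new method). The palladium hydride may leave the enol before it reinserts, so that C1' is set by uncontrolled tautomerisation. Palladium may also walk into the C2' chain or eliminate toward the benzylic C1–H, the face selection may be poor, and the aldehyde may epimerise while warm. Fallback, using known chemistry: it sets out from enoate 17. Bu3SnH and AIBN in toluene at 90 °C (slow addition of the hydride) would generate the C8a aryl radical, which closes ring B 6-exo onto C1 of the enoate; the α-ester radical is then reduced by Bu3SnH to ethyl (2S,6S)-7-((tert-butyldimethylsilyl)oxy)-2-[(1S,4R)-5,6-dimethoxy-4-methyl-1,2,3,4-tetrahydronaphthalen-1-yl]-6-methylheptanoate F1. In this variant both new centres arise under substrate control only (the C4 methyl for C1, allylic strain in the hydrogen transfer for C1'), so the wanted isomer would have to be separated by chromatography. LiAlH4 in THF at 0 °C would then reduce F1 to alcohol 20, where the route is rejoined.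

2. Step 16. Bromide may displace the boron alkoxides at C1'' and C6' during the demethylation, and the crowded C5 methyl ether may cleave slowly enough to demand forcing conditions. Fallback: it sets out from 24. Acetylation (Ac2O, pyridine, DMAP, then aqueous work-up to hydrolyse the mixed anhydride) would give (5R,8S)-8-[(2S,6S)-1,7-diacetoxy-6-methylheptan-2-yl]-3,4-dimethoxy-5-methyl-5,6,7,8-tetrahydronaphthalene-2-carboxylic acid F2, whose primary oxygens are no longer open to substitution. BBr3 in CH2Cl2 at −78 → 0 °C would give (5R,8S)-8-[(2S,6S)-1,7-diacetoxy-6-methylheptan-2-yl]-3,4-dihydroxy-5-methyl-5,6,7,8-tetrahydronaphthalene-2-carboxylic acid F3. LiOH in degassed THF–H2O followed by HCl would remove the acetates and deliver 25.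

3. Step 8. C-alkylation of the stabilised ylide by an unactivated primary iodide may be slow, with loss of the iodide through elimination. Fallback: it sets out from iodide 13. The sodium salt of triethyl phosphonoacetate (NaH, THF–DMSO, 50 °C) would be alkylated to ethyl (6S)-7-((tert-butyldimethylsilyl)oxy)-2-(diethoxyphosphoryl)-6-methylheptanoate F4. Horner–Wadsworth–Emmons olefination of aldehyde 8 with F4 (NaH, THF, 0 °C → rt) would give enoate 17 after chromatographic removal of the Z isomer, and the route continues from 17.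

Further compounds

F1 | step 11 | ethyl (2S,6S)-7-((tert-butyldimethylsilyl)oxy)-2-[(1S,4R)-5,6-dimethoxy-4-methyl-1,2,3,4-tetrahydronaphthalen-1-yl]-6-methylheptanoate | CCOC(=O)[C@@H](CCC[C@H](C)CO[Si](C)(C)C(C)(C)C)[C@@H]1CC[C@@H](C)c2c1ccc(OC)c2OC
F2 | step 16 | (5R,8S)-8-[(2S,6S)-1,7-diacetoxy-6-methylheptan-2-yl]-3,4-dimethoxy-5-methyl-5,6,7,8-tetrahydronaphthalene-2-carboxylic acid | CC(=O)OC[C@@H](C)CCC[C@H](COC(C)=O)[C@@H]1CC[C@@H](C)c2c1cc(C(=O)O)c(OC)c2OC
F3 | step 16 | (5R,8S)-8-[(2S,6S)-1,7-diacetoxy-6-methylheptan-2-yl]-3,4-dihydroxy-5-methyl-5,6,7,8-tetrahydronaphthalene-2-carboxylic acid | CC(=O)OC[C@@H](C)CCC[C@H](COC(C)=O)[C@@H]1CC[C@@H](C)c2c1cc(C(=O)O)c(O)c2O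
F4 | step 8 | ethyl (6S)-7-((tert-butyldimethylsilyl)oxy)-2-(diethoxyphosphoryl)-6-methylheptanoate | CCOC(=O)C(CCC[C@H](C)CO[Si](C)(C)C(C)(C)C)P(=O)(OCC)OCC
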